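**Plan**

Numbering: lactone OCH2 is C1, ring CH is C2, ring carbon is C3, lactone carbonyl is C20; the chain runs C4 to C15, with C19H2OH on C7, C18H2OAc on C11, and C16H2OH plus C17H3 on C15. C11 is a CH bearing one oxygenated one-carbon arm (C18) and two CH2-linked chains (C10, C12). That is the imprint of two carbon groups added across a vinylboron unit C10=C11 whose boron later becomes C18; the only ring (butenolide O, C1, C2, C3, C20) is remote and is made late.
Retrosynthesis: C18–C11 is traced back to a C11–B bond; C3–C4 and the lactone C20–O bond are cut to an allyl group (C4–C6) and a four-carbon hydroxyalkynoate; C11–C12 and C9–C10 are then cut together, giving a tail alkyllithium (C12–C17), vinylboronic pinacol ester (C10, C11) and a head E-alkenyl bromide (C4–C9, C19).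
Forward: the tail iodide (7 steps) and head bromide (6 steps) are joined with the vinylboron unit in one three-component coupling. Boron is then homologated, oxidised and acetylated (C18H2OAc), the butenolide is annulated onto the allyl group (the only ring closure, by lactonisation), C5=C6 and C8=C9 are hydrogenated, and the silyl ethers are removed.
Stereochemistry: C7 comes from a titanium-enolate hydroxymethylation of an (R)-4-benzyloxazolidinone imide; C11 from the chiral ferrocenyl diphosphine on palladium during the metallate shift; Z-C14=C15 from a Still–Gennari olefination. The CIP letters at C7 and C11 change along the route only because substituent priorities change; no centre is inverted.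

Key step: step 14

Assumption: the (Sp,Sp) antipode of the ferrocenyl diphosphine is taken to direct the shift to the face of C11 that gives the 11S boronate 21; should a model coupling show the opposite sense, the (Rp,Rp) antipode is used with nothing else changed.

**Route**

Step 1
Reactants: 1 propane-1,3-diol
Product: 2 3-[(4-methoxybenzyl)oxy]propan-1-ol
Conditions: NaH (1 equiv), PMBCl (1 equiv), n-Bu4NI (cat.), THF/DMF, 0 °C to rt; diol in threefold excess
Reagents that add atoms: 4-methoxybenzyl chloride (PMBCl), COc1ccc(CCl)cc1
Why: Williamson etherification of the monoalkoxide; the excess of symmetrical diol should suppress bis-alkylation, and unreacted diol is removed by aqueous extraction.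

Step 2
Reactants: 2 3-[(4-methoxybenzyl)oxy]propan-1-ol
Product: 3 3-[(4-methoxybenzyl)oxy]propanal
Conditions: TEMPO (10 mol%), PhI(OAc)2 (1.1 equiv), CH2Cl2, rt
Reagents that add atoms: none
Why: TEMPO-catalysed oxoammonium oxidation of a primary alcohol stops at the aldehyde, and the nearly neutral medium should avoid β-elimination of the PMB ether.

Step 3
Reactants: 3 3-[(4-methoxybenzyl)oxy]propanal; 4 ethyl 2-[bis(2,2,2-trifluoroethoxy)phosphoryl]propanoate
Product: 5 ethyl (2Z)-5-[(4-methoxybenzyl)oxy]-2-methylpent-2-enoate
Conditions: KN(SiMe3)2, 18-crown-6, THF, −78 °C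
Reagents that add atoms: none
Why: Still–Gennari olefination; the electron-poor trifluoroethyl phosphonate with a crown-separated potassium counter-ion eliminates under kinetic control and should give the Z trisubstituted enoate, with the chain cis to the ester (the future Z-C14=C15).

Step 4
Reactants: 5 ethyl (2Z)-5-[(4-methoxybenzyl)oxy]-2-methylpent-2-enoate
Product: 6 (2Z)-5-[(4-methoxybenzyl)oxy]-2-methylpent-2-en-1-ol
Conditions: i-Bu2AlH (2.5 equiv), CH2Cl2, −78 °C; aq. potassium sodium tartrate
Reagents that add atoms: none
Why: 1,2-reduction of the conjugated ester by i-Bu2AlH gives the allylic alcohol without touching the alkene geometry.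

Step 5
Reactants: 6 (2Z)-5-[(4-methoxybenzyl)oxy]-2-methylpent-2-en-1-ol
Product: 7 tert-butyl({(2Z)-5-[(4-methoxybenzyl)oxy]-2-methylpent-2-en-1-yl}oxy)dimethylsilane
Conditions: TBSCl, imidazole, DMF, 0 °C to rt
Reagents that add atoms: tert-butyldimethylsilyl chloride (TBSCl), CC(C)(C)[Si](C)(C)Cl
Why: Imidazole-promoted silylation of the primary allylic alcohol installs the C16 protecting group that is carried to the end.

Step 6
Reactants: 7 tert-butyl({(2Z)-5-[(4-methoxybenzyl)oxy]-2-methylpent-2-en-1-yl}oxy)dimethylsilane
Product: 8 (3Z)-5-{[tert-butyl(dimethyl)silyl]oxy}-4-methylpent-3-en-1-ol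
Conditions: DDQ (1.2 equiv), CH2Cl2/pH 7 phosphate buffer (10:1), 0 °C
Reagents that add atoms: none
Why: Oxidative PMB ether cleavage; DDQ oxidises only the electron-rich benzylic position, so the silyl ether and the trisubstituted alkene should survive.

Step 7
Reactants: 8 (3Z)-5-{[tert-butyl(dimethyl)silyl]oxy}-4-methylpent-3-en-1-ol
Product: 9 tail iodide tert-butyl{[(2Z)-5-iodo-2-methylpent-2-en-1-yl]oxy}dimethylsilane
Conditions: I2, PPh3, imidazole, CH2Cl2, 0 °C
Reagents that add atoms: iodine, [I][I]
Why: Appel-type (Garegg–Samuelsson) iodination; the alkoxyphosphonium ion is displaced by iodide at the unhindered primary carbon under conditions that leave the allylic silyl ether alone.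

Step 8
Reactants: 10 (4R)-4-benzyl-1,3-oxazolidin-2-one; 11 pent-4-enoyl chloride
Product: 12 (4R)-4-benzyl-3-(pent-4-enoyl)-1,3-oxazolidin-2-one
Conditions: n-BuLi, THF, −78 °C; then 11, −78 to 0 °C
Reagents that add atoms: none
Why: N-acylation of the lithiated oxazolidinone with the acid chloride is the standard route to the chiral imide.

Step 9
Reactants: 12 (4R)-4-benzyl-3-(pent-4-enoyl)-1,3-oxazolidin-2-one
Product: 13 (4R)-4-benzyl-3-[(2S)-2-(hydroxymethyl)pent-4-enoyl]-1,3-oxazolidin-2-one
Conditions: TiCl4 (1.05 equiv), i-Pr2NEt (1.1 equiv), CH2Cl2, 0 °C; then 1,3,5-trioxane (1.2 equiv), TiCl4 (1.05 equiv), 0 °C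
Reagents that add atoms: 1,3,5-trioxane, C1OCOCO1
Why: Auxiliary-controlled titanium-enolate hydroxymethylation (aldol-type addition to formaldehyde released from trioxane by TiCl4); the chelated Z chlorotitanium enolate is attacked on the face opposite the benzyl group, which sets C7.

Step 10
Reactants: 13 (4R)-4-benzyl-3-[(2S)-2-(hydroxymethyl)pent-4-enoyl]-1,3-oxazolidin-2-one
Product: 14 (4R)-4-benzyl-3-[(2S)-2-({[tert-butyl(dimethyl)silyl]oxy}methyl)pent-4-enoyl]-1,3-oxazolidin-2-one
Conditions: TBSCl, imidazole, DMF, rt
Reagents that add atoms: tert-butyldimethylsilyl chloride (TBSCl), CC(C)(C)[Si](C)(C)Cl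
Why: Silylation of the primary alcohol protects C19–OH and blocks retro-aldol loss of formaldehyde in the next step.

Step 11
Reactants: 14 (4R)-4-benzyl-3-[(2S)-2-({[tert-butyl(dimethyl)silyl]oxy}methyl)pent-4-enoyl]-1,3-oxazolidin-2-one
Product: 15 (2R)-2-({[tert-butyl(dimethyl)silyl]oxy}methyl)pent-4-en-1-ol
Conditions: LiBH4, MeOH (1 equiv), Et2O, 0 °C; cold aq. NH4Cl quench
Reagents that add atoms: none
Why: Reductive cleavage of the imide by LiBH4 gives the primary alcohol and releases the auxiliary; the cold, brief treatment and quench should prevent silyl migration between the two primary oxygens, which would erode C7.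

Step 12
Reactants: 15 (2R)-2-({[tert-butyl(dimethyl)silyl]oxy}methyl)pent-4-en-1-ol
Product: 16 (2S)-2-({[tert-butyl(dimethyl)silyl]oxy}methyl)pent-4-enal
Conditions: TEMPO (10 mol%), PhI(OAc)2 (1.1 equiv), CH2Cl2, 0 °C to rt; used crude
Reagents that add atoms: none
Why: TEMPO-catalysed oxoammonium oxidation is free of base, so the α-stereocentre C7 of the aldehyde should not epimerise and the β-silyloxy group should not eliminate.

Step 13
Reactants: 16 (2S)-2-({[tert-butyl(dimethyl)silyl]oxy}methyl)pent-4-enal
Product: 17 head bromide tert-butyl{[(2R,3E)-4-bromo-2-(prop-2-en-1-yl)but-3-en-1-yl]oxy}dimethylsilane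
Conditions: CrBr2 (6 equiv), CHBr3 (2 equiv), THF, 0 °C to rt
Reagents that add atoms: bromoform, BrC(Br)Br
Why: Takai olefination; the geminal dichromium species from bromoform adds to the aldehyde and eliminates to the E-bromoalkene under non-basic conditions that spare C7, and the use of CrBr2 in place of CrCl2 avoids halogen scrambling.

Step 14
Reactants: 9 tail iodide; 18 vinylboronic acid pinacol ester; 17 head bromide
Product: 21 C11 secondary pinacol boronate joining tail and head (7R,11S), via tail alkyllithium 19 (not isolated), via lithium vinylboron ate complex 20 (not isolated)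
Conditions: 9, t-BuLi (2.0 equiv), Et2O, −78 °C; 18, −78 °C to rt; solvent exchanged for THF; 17, Pd(OAc)2 (3 mol%), (Sp,Sp)-1,1'-bis[bis(4-methoxy-3,5-dimethylphenyl)phosphino]-2,2'-bis[α-(dimethylamino)benzyl]ferrocene (MandyPhos type, 3.6 mol%), KOSO2CF3 (2.5 equiv), THF, 60 °C
Reagents that add atoms: none
Why: Lithium–iodine exchange on 9 gives the primary alkyllithium 19, which adds to boron of 18 to form the tetracoordinate ate complex 20; oxidative addition of 17 to zerovalent palladium gives an alkenyl complex of divalent palladium that, once potassium trifluoromethanesulfonate has removed halide as insoluble KBr and KI, binds the vinyl group of 20 and induces an anti 1,2-shift of C12 from boron to C11 while the metal bonds C10, after which reductive elimination forms C9–C10 with retention of the E geometry. The closest known reaction type is the palladium-catalysed enantioselective conjunctive cross-coupling of vinylboron ate complexes bearing alkyl migrating groups with aryl or alkenyl halides and triflates. No ring is closed in this step. The new stereocentre C11 is set by the chiral diphosphine on palladium, which selects one enantiotopic face of the bound vinyl group during the metallate shift and therefore acts independently of the remote C7. The step needs migration of the primary alkyl carbon rather than a pinacol oxygen (secured by the far higher migratory aptitude of carbon in the pinacolato ate complex), the metallate shift rather than direct vinyl transmetallation (favoured by the wide-bite-angle ligand on a halide-free cationic palladium centre), and no Heck cyclisation onto the allyl group of 17 (excluded because the palladium-bearing carbon of the E-alkenyl unit lies trans to the chain that carries that alkene).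

Step 15
Reactants: 21 C11 secondary pinacol boronate
Product: 23 C18 primary alcohol (7R,11S), via homologated C18 pinacol boronate 22 (not isolated)
Conditions: ClCH2I (3 equiv), n-BuLi (2.5 equiv), THF, −78 °C to rt; then NaOH (3 M aq.), H2O2 (30% aq.), 0 °C to rt
Reagents that add atoms: chloroiodomethane, ClCI; hydrogen peroxide, OO
Why: Matteson homologation; LiCH2Cl formed in the flask adds to boron and C11 migrates to the CH2 carbon with loss of chloride and retention at C11, after which alkaline peroxide oxidises the new primary C18–B bond to C18–OH without affecting the alkenes or silyl ethers.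

Step 16
Reactants: 23 C18 primary alcohol
Product: 24 C18 acetate (7R,11S)
Conditions: Ac2O, pyridine, DMAP (cat.), CH2Cl2, 0 °C to rt
Reagents that add atoms: acetic anhydride, CC(=O)OC(C)=O
Why: DMAP-catalysed acylation of the only free hydroxyl group places the acetate on C18 while C16 and C19 are still silylated, which differentiates the three primary oxygens.

Step 17
Reactants: 24 C18 acetate; 25 ethyl 4-hydroxybut-2-ynoate
Product: 27 diene butenolide (7S,11S), via hydroxy enoate 26 (not isolated)
Conditions: 25 (1.5 equiv), CpRu(cod)Cl (chloro(cyclopentadienyl)(1,5-cyclooctadiene)ruthenium, 5–10 mol%), MeOH, 65 °C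
Reagents that add atoms: none
Why: Ruthenium-catalysed Alder-ene coupling of a monosubstituted alkene with a γ-hydroxy alkynoate; oxidative cyclisation to a ruthenacyclopentene joins C4 to the alkyne carbon next to the ester (C3), β-hydride elimination from C6 and reductive elimination give E-C5=C6 and a trisubstituted alkene with CH2OH cis to the ester, so lactonisation to the butenolide follows, while the 1,2-disubstituted and trisubstituted alkenes are too hindered to enter the metallacycle.

Step 18
Reactants: 27 diene butenolide
Product: 28 saturated bis-silyl ether acetate (7S,11R)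
Conditions: H2 (1 atm), RhCl(PPh3)3 (15 mol%), benzene/EtOH (1:1), rt
Reagents that add atoms: none
Why: Homogeneous hydrogenation with RhCl(PPh3)3 discriminates by substitution, so the two 1,2-disubstituted alkenes C5=C6 and C8=C9 should be reduced while the trisubstituted C14=C15 and the conjugated trisubstituted butenolide alkene remain, and neither C7 nor C11 is touched.

Step 19
Reactants: 28 saturated bis-silyl ether acetate
Product: 29 CNP0325245.2 (7S,11R,14Z)
Conditions: HF·pyridine, pyridine, THF, 0 °C to rt
Reagents that add atoms: none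
Why: Fluoride-mediated desilylation of both primary TBS ethers in a pyridine-buffered, non-basic medium, in which the primary acetate should neither hydrolyse nor migrate and the base-sensitive butenolide is not deprotonated.

**Compound list**

1 | propane-1,3-diol | OCCCO | starting material
2 | 3-[(4-methoxybenzyl)oxy]propan-1-ol | COc1ccc(COCCCO)cc1 | intermediate
3 | 3-[(4-methoxybenzyl)oxy]propanal | COc1ccc(COCCC=O)cc1 | intermediate
4 | ethyl 2-[bis(2,2,2-trifluoroethoxy)phosphoryl]propanoate | CCOC(=O)C(C)P(=O)(OCC(F)(F)F)OCC(F)(F)F | starting material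
5 | ethyl (2Z)-5-[(4-methoxybenzyl)oxy]-2-methylpent-2-enoate | COc1ccc(COCC/C=C(/C)C(=O)OCC)cc1 | intermediate
6 | (2Z)-5-[(4-methoxybenzyl)oxy]-2-methylpent-2-en-1-ol | COc1ccc(COCC/C=C(/C)CO)cc1 | intermediate
7 | tert-butyl({(2Z)-5-[(4-methoxybenzyl)oxy]-2-methylpent-2-en-1-yl}oxy)dimethylsilane | COc1ccc(COCC/C=C(/C)CO[Si](C)(C)C(C)(C)C)cc1 | intermediate
8 | (3Z)-5-{[tert-butyl(dimethyl)silyl]oxy}-4-methylpent-3-en-1-ol | OCC/C=C(/C)CO[Si](C)(C)C(C)(C)C | intermediate
9 | tail iodide, tert-butyl{[(2Z)-5-iodo-2-methylpent-2-en-1-yl]oxy}dimethylsilane (C12–C17) | ICC/C=C(/C)CO[Si](C)(C)C(C)(C)C | intermediate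
10 | (4R)-4-benzyl-1,3-oxazolidin-2-one | O=C1N[C@H](Cc2ccccc2)CO1 | starting material
11 | pent-4-enoyl chloride | C=CCCC(Cl)=O | starting material
12 | (4R)-4-benzyl-3-(pent-4-enoyl)-1,3-oxazolidin-2-one | C=CCCC(=O)N1[C@H](Cc2ccccc2)COC1=O | intermediate
13 | (4R)-4-benzyl-3-[(2S)-2-(hydroxymethyl)pent-4-enoyl]-1,3-oxazolidin-2-one | O=C(N1[C@H](Cc2ccccc2)COC1=O)[C@H](CO)CC=C | intermediate
14 | (4R)-4-benzyl-3-[(2S)-2-({[tert-butyl(dimethyl)silyl]oxy}methyl)pent-4-enoyl]-1,3-oxazolidin-2-one | O=C(N1[C@H](Cc2ccccc2)COC1=O)[C@H](CO[Si](C)(C)C(C)(C)C)CC=C | intermediate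
15 | (2R)-2-({[tert-butyl(dimethyl)silyl]oxy}methyl)pent-4-en-1-ol | OC[C@H](CO[Si](C)(C)C(C)(C)C)CC=C | intermediate
16 | (2S)-2-({[tert-butyl(dimethyl)silyl]oxy}methyl)pent-4-enal | O=C[C@H](CO[Si](C)(C)C(C)(C)C)CC=C | intermediate
17 | head bromide, tert-butyl{[(2R,3E)-4-bromo-2-(prop-2-en-1-yl)but-3-en-1-yl]oxy}dimethylsilane (C4–C9, C19) | Br/C=C/[C@H](CO[Si](C)(C)C(C)(C)C)CC=C | intermediate
18 | vinylboronic acid pinacol ester, 2-ethenyl-4,4,5,5-tetramethyl-1,3,2-dioxaborolane (C10, C11) | C=CB1OC(C)(C)C(C)(C)O1 | starting material
19 | tail alkyllithium, [(3Z)-5-{[tert-butyl(dimethyl)silyl]oxy}-4-methylpent-3-en-1-yl]lithium | [Li]CC/C=C(/C)CO[Si](C)(C)C(C)(C)C | intermediate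
20 | lithium vinylboron ate complex of 19 and 18 (tetracoordinate pinacolato borate) | [Li+].C=C[B-]1(CC/C=C(/C)CO[Si](C)(C)C(C)(C)C)OC(C)(C)C(C)(C)O1 | intermediate
21 | C11 secondary pinacol boronate (7R,11S; E-C8=C9, Z-C14=C15, C16 and C19 as TBS ethers, allyl C4–C6) | CC1(C)OB(OC1(C)C)[C@@H](CC/C=C(/C)CO[Si](C)(C)C(C)(C)C)C/C=C/[C@H](CO[Si](C)(C)C(C)(C)C)CC=C | intermediate
22 | homologated C18 primary pinacol boronate (7R,11S) | CC1(C)OB(C[C@@H](CC/C=C(/C)CO[Si](C)(C)C(C)(C)C)C/C=C/[C@H](CO[Si](C)(C)C(C)(C)C)CC=C)OC1(C)C | intermediate
23 | C18 primary alcohol (7R,11S) | OC[C@@H](CC/C=C(/C)CO[Si](C)(C)C(C)(C)C)C/C=C/[C@H](CO[Si](C)(C)C(C)(C)C)CC=C | intermediate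
24 | C18 acetate (7R,11S) | CC(=O)OC[C@@H](CC/C=C(/C)CO[Si](C)(C)C(C)(C)C)C/C=C/[C@H](CO[Si](C)(C)C(C)(C)C)CC=C | intermediate
25 | ethyl 4-hydroxybut-2-ynoate | CCOC(=O)C#CCO | starting material
26 | hydroxy enoate from the Alder-ene coupling (C3=C2 with CH2OH cis to CO2Et, E-C5=C6; 7S,11S) | CC(=O)OC[C@@H](CC/C=C(/C)CO[Si](C)(C)C(C)(C)C)C/C=C/[C@H](CO[Si](C)(C)C(C)(C)C)/C=C/C/C(C(=O)OCC)=C/CO | intermediate
27 | diene butenolide (E-C5=C6, E-C8=C9; 7S,11S) | CC(=O)OC[C@@H](CC/C=C(/C)CO[Si](C)(C)C(C)(C)C)C/C=C/[C@H](CO[Si](C)(C)C(C)(C)C)/C=C/CC1=CCOC1=O | intermediate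
28 | saturated bis-TBS ether acetate (7S,11R) | CC(=O)OC[C@@H](CC/C=C(/C)CO[Si](C)(C)C(C)(C)C)CCC[C@H](CO[Si](C)(C)C(C)(C)C)CCCC1=CCOC1=O | intermediate
29 | CNP0325245.2 (7S,11R,14Z) | CC(=O)OC[C@@H](CC/C=C(/C)CO)CCC[C@H](CO)CCCC1=CCOC1=O | target

**Step count and risks**

Total step count: 19. Longest linear sequence: 13 steps (steps 1–7 and 14–19, from propane-1,3-diol); the head branch (steps 8–13) has 6 steps before convergence.

Steps most likely to fail:

Step 14. The catalyst may be inhibited by lithium iodide carried over from the exchange, the vinyl group may transfer directly (Suzuki-type coupling), or enantiofacial control may fall with partners this functionalised. The fallback sets out from iodide 9: exchange with t-BuLi and quenching with 2-isopropoxy-4,4,5,5-tetramethyl-1,3,2-dioxaborolane gives the tail pinacol boronic ester F1, which is purified free of halide. Halide-free vinyllithium, made from tetravinylstannane and n-BuLi, is added to F1 to give the same ate complex 20 from the other side. Coupling with 17 under the conditions of step 14 returns to the route at boronate 21.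

Step 17. Turnover may stall through chelation of the 1,5-diene to ruthenium, or the skipped diene may isomerise before lactonisation. The fallback sets out from acetate 24: chemoselective hydroboration of the terminal alkene with 9-BBN gives the C4 B-alkyl-9-borabicyclo[3.3.1]nonane F2, used in solution. B-alkyl Suzuki–Miyaura coupling with 3-bromofuran-2(5H)-one (PdCl2(dppf), AsPh3, K3PO4, DMF/THF/H2O, rt) gives the C8=C9 mono-ene butenolide F3, in which C4–C6 is already saturated. Hydrogenation of the remaining C8=C9 with RhCl(PPh3)3 and H2 returns to the route at compound 28.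

Step 18. The double bonds may migrate into conjugation through the doubly allylic C7–H, which would erode C7 or leave a trisubstituted alkene that resists reduction; the butenolide may also be partly reduced on long exposure. The fallback sets out from 27 and replaces metal-catalysed hydrogenation by diimide, generated from 2-nitrobenzenesulfonyl hydrazide and Et3N in CH2Cl2 at rt. Its concerted syn hydrogen transfer involves no metal hydride and is faster for 1,2-disubstituted than for trisubstituted or conjugated alkenes. It returns to the route at 28; no new compound arises on this path (F0).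

**Further compounds**

F1 | step 14 | tail pinacol boronic ester, 2-[(3Z)-5-{[tert-butyl(dimethyl)silyl]oxy}-4-methylpent-3-en-1-yl]-4,4,5,5-tetramethyl-1,3,2-dioxaborolane | CC1(C)OB(CC/C=C(/C)CO[Si](C)(C)C(C)(C)C)OC1(C)C
F2 | step 17 | C4 B-alkyl-9-borabicyclo[3.3.1]nonane from 24 (7R,11S) | CC(=O)OC[C@@H](CC/C=C(/C)CO[Si](C)(C)C(C)(C)C)C/C=C/[C@H](CO[Si](C)(C)C(C)(C)C)CCCB1C2CCCC1CCC2
F3 | step 17 | C8=C9 mono-ene butenolide, bis-TBS ether acetate (7R,11S) | CC(=O)OC[C@@H](CC/C=C(/C)CO[Si](C)(C)C(C)(C)C)C/C=C/[C@H](CO[Si](C)(C)C(C)(C)C)CCCC1=CCOC1=O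
F0 | step 18 | none | none
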